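Count turnovers on this flask before you trust any length.

    Ly → Ju (k1 = 2.4 × 10⁻⁵ s⁻¹)
    Ez + Ly ⇌ Wy + Ej (K2 = 16, k2 = 0.0041 L mol⁻¹ s⁻¹)
    Ej → Jo (k3 = 3.4 × 10⁻⁴ s⁻¹)

Ez 0.10 M; Ly 0.0980 M; time 6.0 h

- each molecule carries two end groups: a chain counts once for every two ends that are left, dead ends included; the units are half of the end groups of the two monomers charged
- run time (flask): 6.0 h

* whether the average number of monomer units in a chain (unreacted monomers counted as chains of one) reaches 3.0 by 6.0 h (no / yes)
* average number of monomer units in a chain (unreacted monomers counted as chains of one) at 6.0 h

Start with the clock, and work in fractions of the Ez charge. Multiply 0.0041 L mol⁻¹ s⁻¹ by 0.10 M and 6.0 h: that turnover count, n, is 8.86, and with ends that never die, equal charges and no way back, the length is one more, 9.86.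

Now make a budget, the second way. Each link takes one Ez and one Ly, but Ly, the limiting reagent, also goes to Ju. Divide the two rates, taking the forward step alone: dead Ly per Ez consumed is s over the Ez fraction left, with s = 0.0585. Sum this as Ez falls to fraction f: dead Ly is s times the logarithm of one over f. At zero Ly, f equals the gap between the charges, 2.00%, plus that dead Ly. Ends left are Ez ends and dead ends, twice f less the gap, and the length is charged ends over ends left.

Put the clock's Ez into the logarithm and reckon as if Ly stood at zero: f is 15.4% and the length 6.88, so my answer on reaching 3.0 is yes. The two ways part, the clock standing higher, and the clock is the one that cheats: it books links on Ly that has gone to Ju.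

Feed the budget its own f, which gives 13.0%, then 14.0%. That last f gives my estimate of the dead-end ceiling, the length at which Ly reaches zero with its dead share paid: 7.64, far under the 99.0 that unequal ends alone allow.

The forecast says yes and 5.6, lower than my figure, holding that “the reverse step costs little because Ej is steadily drained to Jo”.

The flask gives yes and 6.00, passing 3.0 at 1.58 h. Take the loss of Ej to Jo away and the length at the asked time falls from 6.00 to 3.87, the largest single effect on this flask. With that drain in place, the flask stands under its estimated ceiling of 7.64, with 4.7% of its Ly still unbound at 6.00 h. Run the same flask for twice the time and the length is 7.20, closer to the ceiling but still below it.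

(The numbers of this flask were drawn at random within sensible limits; no experiment stands behind them.)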